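**Plan**

- Retrosynthesis: the 17 benzyl ethers and both gallate esters come off last. Ring C is then cut at C3–C4 and O1–C2, giving a ring-A salicylaldehyde (C4 as CHO, O1–H ortho to it) and a ring-B cinnamaldehyde. The open chain is cut at C-γ–ring D (terminal epoxide + aryl-metal) and at C-α–C6 of ring A (cis-epoxy alcohol + aryl-metal).
- Forward: the open chain is built first (cis-glycidate → cis-epoxy alcohol → diaryl diol → terminal epoxide → 1,3-diarylpropan-2-ol). It sits on C6 because the only silyl-masked oxygen, the later O1, is para to it. Ring A is then formylated, ring C is closed in one operation, and C3–CHO is converted to C3=O, then C3–OH, then both gallates, then hydrogenolysis.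
- Enabling feature: O1 of ring A is ortho to C4a, so C4 can be carried as a salicylaldehyde carbonyl. O1 adds reversibly to the enal β-carbon (C2, benzylic to ring B), and the enamine carbon C3, made nucleophilic by a formyl helper, closes ring C onto C4. The helper is later exchanged for the C3 oxygen by Baeyer–Villiger oxidation.
- Stereochemistry: C-α and C-β come from Jacobsen–Katsuki epoxidation of a (Z)-cinnamate and SN2 opening of the cis-epoxide. C2 comes from the prolinol silyl ether catalyst in the ring closure. C3 comes from hydride attack anti to ring B on the flavan-3-one.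
- Naming used below: rings A, B, C are the flavan rings; ring D is the free phloroglucinol ring; ring E is the pyrogallol ring on the methine; C-α, C-β, C-γ are the methine, carbinol and methylene carbons of the open chain.

Key step: step 11

Remark on the chemistry: the configuration is taken as drawn, (2R,3R) in the flavan and R at C-α, S at C-β in the open chain; compounds 1, 5, 12 and 24 are assumed to be catalogue items (otherwise each is one benzylation from the parent phenol).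

**Step 1**
Reactants: 1 3,4,5-tris(benzyloxy)benzaldehyde
Product: 2 ethyl (Z)-3-[3,4,5-tris(benzyloxy)phenyl]prop-2-enoate
Conditions: (PhO)2P(O)CH2CO2Et, NaH, THF, −78 → 0 °C
Reagents that add atoms: ethyl (diphenoxyphosphoryl)acetate, CCOC(=O)CP(=O)(Oc1ccccc1)Oc1ccccc1
Why: (Z)-selective Horner–Wadsworth–Emmons olefination; the electron-poor diaryl phosphonate should make oxaphosphetane collapse faster than equilibration, so the kinetic cis-alkene is expected.

**Step 2**
Reactants: 2 ethyl (Z)-3-[3,4,5-tris(benzyloxy)phenyl]prop-2-enoate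
Product: 3 ethyl (2R,3R)-3-[3,4,5-tris(benzyloxy)phenyl]oxirane-2-carboxylate (cis)
Conditions: (R,R)-(salen)MnCl (salen = N,N'-bis(3,5-di-tert-butylsalicylidene)-1,2-cyclohexanediamine dianion; cat.), 4-phenylpyridine N-oxide, aq. NaOCl (pH 11), CH2Cl2, 0 °C
Reagents that add atoms: sodium hypochlorite, [Na+].[O-]Cl
Why: Jacobsen–Katsuki epoxidation of a cis-cinnamate ester; the (R,R)-salen ligand should direct oxygen transfer to the face that gives the (2R,3R)-cis-glycidate, and any trans-epoxide formed by radical collapse is removed by chromatography.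

**Step 3**
Reactants: 3 ethyl (2R,3R)-3-[3,4,5-tris(benzyloxy)phenyl]oxirane-2-carboxylate
Product: 4 [(2S,3R)-3-[3,4,5-tris(benzyloxy)phenyl]oxiran-2-yl]methanol (cis)
Conditions: NaBH4, EtOH/THF, 0 °C → rt
Reagents that add atoms: none
Why: Borohydride reduction of an α-oxygenated (activated) ester, which should leave the epoxide intact; no stereocentre is touched, and the C2 descriptor changes from R to S only through CIP ranking.

**Step 4**
Reactants: 5 3,5-bis(benzyloxy)phenol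
Product: 6 [3,5-bis(benzyloxy)phenoxy]tri(propan-2-yl)silane
Conditions: i-Pr3SiCl, imidazole, DMF, rt
Reagents that add atoms: chlorotri(propan-2-yl)silane, CC(C)[Si](Cl)(C(C)C)C(C)C
Why: Silyl ether formation; the bulky, weakly coordinating silyloxy group marks the future O1 and leaves the position between the two benzyloxy groups as the only doubly activated site for lithiation.

**Step 5**
Reactants: 6 [3,5-bis(benzyloxy)phenoxy]tri(propan-2-yl)silane; 4 [(2S,3R)-3-[3,4,5-tris(benzyloxy)phenyl]oxiran-2-yl]methanol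
Product: 9 (2R,3R)-3-{2,6-bis(benzyloxy)-4-[tri(propan-2-yl)silyloxy]phenyl}-3-[3,4,5-tris(benzyloxy)phenyl]propane-1,2-diol, via aryllithium 7 (not isolated), via arylmagnesium bromide 8 (not isolated)
Conditions: 6 (excess), n-BuLi, THF, 0 °C; MgBr2·OEt2; CuI (cat.), then 4, −40 → 0 °C; aq. NH4Cl
Reagents that add atoms: none
Why: Directed ortho-lithiation between the two benzyloxy groups, then copper-catalysed Grignard opening of the 3-aryl-2,3-epoxy alcohol at its benzylic carbon with SN2 inversion, should set C-α and place the chain para to the silyloxy oxygen; C-β is not touched.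

**Step 6**
Reactants: 9 (2R,3R)-3-{2,6-bis(benzyloxy)-4-[tri(propan-2-yl)silyloxy]phenyl}-3-[3,4,5-tris(benzyloxy)phenyl]propane-1,2-diol
Product: 11 (2R)-2-[(R)-{2,6-bis(benzyloxy)-4-[tri(propan-2-yl)silyloxy]phenyl}[3,4,5-tris(benzyloxy)phenyl]methyl]oxirane, via primary tosylate alkoxide 10 (not isolated)
Conditions: NaH, 1-tosylimidazole, THF, 0 °C → rt
Reagents that add atoms: none
Why: One-pot diol-to-epoxide conversion; the primary alkoxide should be sulfonylated selectively and the secondary alkoxide then closes by intramolecular Williamson substitution (3-exo-tet), so the C-β–O bond is never broken and its configuration is retained.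

**Step 7**
Reactants: 12 1,3,5-tris(benzyloxy)benzene; 11 (2R)-2-[(R)-{2,6-bis(benzyloxy)-4-[tri(propan-2-yl)silyloxy]phenyl}[3,4,5-tris(benzyloxy)phenyl]methyl]oxirane
Product: 15 (2S,3R)-3-{2,6-bis(benzyloxy)-4-[tri(propan-2-yl)silyloxy]phenyl}-1-[2,4,6-tris(benzyloxy)phenyl]-3-[3,4,5-tris(benzyloxy)phenyl]propan-2-ol, via aryllithium 13 (not isolated), via arylmagnesium bromide 14 (not isolated)
Conditions: 12, n-BuLi, THF, 0 °C; MgBr2·OEt2; CuI (cat.), then 11, −30 → 0 °C; aq. NH4Cl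
Reagents that add atoms: none
Why: Ortho-lithiation of the symmetric triether and copper-catalysed Grignard opening of the terminal epoxide at its CH2 carbon should attach ring D to C-γ; no stereocentre reacts, and the descriptor at C-β becomes S only through CIP ranking.

**Step 8**
Reactants: 15 (2S,3R)-3-{2,6-bis(benzyloxy)-4-[tri(propan-2-yl)silyloxy]phenyl}-1-[2,4,6-tris(benzyloxy)phenyl]-3-[3,4,5-tris(benzyloxy)phenyl]propan-2-ol
Product: 16 (2S,3R)-3-[2,6-bis(benzyloxy)-4-hydroxyphenyl]-1-[2,4,6-tris(benzyloxy)phenyl]-3-[3,4,5-tris(benzyloxy)phenyl]propan-2-ol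
Conditions: Bu4NF, THF, 0 °C
Reagents that add atoms: none
Why: Fluoride-induced cleavage of the aryl silyl ether should free only the future O1–H; benzyl ethers are inert to fluoride.

**Step 9**
Reactants: 16 (2S,3R)-3-[2,6-bis(benzyloxy)-4-hydroxyphenyl]-1-[2,4,6-tris(benzyloxy)phenyl]-3-[3,4,5-tris(benzyloxy)phenyl]propan-2-ol
Product: 17 4,6-bis(benzyloxy)-2-hydroxy-5-{(1R,2S)-2-hydroxy-3-[2,4,6-tris(benzyloxy)phenyl]-1-[3,4,5-tris(benzyloxy)phenyl]propyl}benzaldehyde
Conditions: MgCl2, Et3N, (CH2O)n, MeCN, reflux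
Reagents that add atoms: formaldehyde (as paraformaldehyde), C=O
Why: Casnati–Skattebøl ortho-formylation; the magnesium phenoxide should deliver formaldehyde only ortho to O1–H, the two ortho sites are constitutionally equivalent and the para site is blocked, so C4 is installed next to O1 without regiochemical ambiguity.

**Step 10**
Reactants: 1 3,4,5-tris(benzyloxy)benzaldehyde
Product: 18 (E)-3-[3,4,5-tris(benzyloxy)phenyl]prop-2-enal
Conditions: Ph3P=CHCHO, toluene, 80 °C
Reagents that add atoms: (triphenylphosphoranylidene)acetaldehyde, O=CC=P(c1ccccc1)(c1ccccc1)c1ccccc1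
Why: Wittig olefination with a stabilised ylide, which should give the (E)-enal under thermodynamic control of the oxaphosphetane.

**Step 11**
Reactants: 17 4,6-bis(benzyloxy)-2-hydroxy-5-{(1R,2S)-2-hydroxy-3-[2,4,6-tris(benzyloxy)phenyl]-1-[3,4,5-tris(benzyloxy)phenyl]propyl}benzaldehyde; 18 (E)-3-[3,4,5-tris(benzyloxy)phenyl]prop-2-enal
Product: 20 (2R)-5,7-bis(benzyloxy)-6-{(1R,2S)-2-hydroxy-3-[2,4,6-tris(benzyloxy)phenyl]-1-[3,4,5-tris(benzyloxy)phenyl]propyl}-2-[3,4,5-tris(benzyloxy)phenyl]-2H-chromene-3-carbaldehyde, via aldol adduct 19 (not isolated)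
Conditions: (S)-α,α-diphenylprolinol trimethylsilyl ether (20 mol %), 2-nitrobenzoic acid (20 mol %), 4 Å molecular sieves, toluene, rt, dark
Reagents that add atoms: none
Why: The amine condenses with enal 18 to an iminium ion, O1 of ring A adds reversibly to its β-carbon (the later C2, benzylic to ring B), and the resulting enamine carbon (the later C3) attacks the ortho formyl carbon (the later C4) in an intramolecular aldol reaction; dehydration of aldol 19 and hydrolysis release 20 and the catalyst. The closest known reaction type is the amine-catalysed domino oxa-Michael–aldol condensation of salicylaldehydes with α,β-unsaturated aldehydes to 2H-chromene-3-carbaldehydes. Ring C closes by C3–C4 bond formation in a 6-(enolexo)-exo-trig mode. The one new stereocentre, C2, is controlled by the catalyst: its diphenyl(silyloxy)methyl group shields one face of the (E)-iminium so that O1 should add to the open face to give 2R, and because the oxa-Michael step is reversible, mismatched adducts can revert until the irreversible aldol–dehydration drains the matched one, so the side-chain centres should not decide the outcome. The step needs O- instead of C-alkylation of ring A and 1,4- instead of 1,2-addition; the formyl group lowers the nucleophilicity of C8 and raises the acidity of O1–H, and the aldol onto C4 is the only six-membered closure open to the enamine. The C3 formyl group is the helper that makes C3 nucleophilic, and it is exchanged for oxygen in step 12.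

**Step 12**
Reactants: 20 (2R)-5,7-bis(benzyloxy)-6-{(1R,2S)-2-hydroxy-3-[2,4,6-tris(benzyloxy)phenyl]-1-[3,4,5-tris(benzyloxy)phenyl]propyl}-2-[3,4,5-tris(benzyloxy)phenyl]-2H-chromene-3-carbaldehyde
Product: 22 (2R)-5,7-bis(benzyloxy)-6-{(1R,2S)-2-hydroxy-3-[2,4,6-tris(benzyloxy)phenyl]-1-[3,4,5-tris(benzyloxy)phenyl]propyl}-2-[3,4,5-tris(benzyloxy)phenyl]chroman-3-one, via enol formate 21 (not isolated)
Conditions: 30 % H2O2, (2-O2NC6H4Se)2 (cat.), CH2Cl2, rt; then KHCO3, MeOH, 0 °C, short; used crude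
Reagents that add atoms: hydrogen peroxide, OO
Why: Baeyer–Villiger (Dakin-type) oxidation of an α,β-unsaturated aldehyde, in which the electron-rich alkenyl group should migrate to give the enol formate, followed by cold methanolysis to the flavan-3-one; C2 is not involved and the brief, cold, weakly basic treatment is meant to keep it from epimerising.

**Step 13**
Reactants: 22 (2R)-5,7-bis(benzyloxy)-6-{(1R,2S)-2-hydroxy-3-[2,4,6-tris(benzyloxy)phenyl]-1-[3,4,5-tris(benzyloxy)phenyl]propyl}-2-[3,4,5-tris(benzyloxy)phenyl]chroman-3-one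
Product: 23 (2R,3R)-5,7-bis(benzyloxy)-6-{(1R,2S)-2-hydroxy-3-[2,4,6-tris(benzyloxy)phenyl]-1-[3,4,5-tris(benzyloxy)phenyl]propyl}-2-[3,4,5-tris(benzyloxy)phenyl]chroman-3-ol
Conditions: LiBH(s-Bu)3 (L-Selectride, excess), LiBr, THF, −78 °C; aq. NH4Cl
Reagents that add atoms: none
Why: Substrate-controlled ketone reduction with a bulky hydride, which should approach C3 from the face opposite ring B and so place the new hydroxyl cis to ring B (3R), as is known for benzyl-protected flavan-3-ones.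

**Step 14**
Reactants: 23 (2R,3R)-5,7-bis(benzyloxy)-6-{(1R,2S)-2-hydroxy-3-[2,4,6-tris(benzyloxy)phenyl]-1-[3,4,5-tris(benzyloxy)phenyl]propyl}-2-[3,4,5-tris(benzyloxy)phenyl]chroman-3-ol; 24 3,4,5-tris(benzyloxy)benzoic acid (two equivalents incorporated)
Product: 25 heptadeca-O-benzyl ether of the target: (2R,3R)-5,7-bis(benzyloxy)-6-{(1R,2S)-2-[3,4,5-tris(benzyloxy)benzoyloxy]-3-[2,4,6-tris(benzyloxy)phenyl]-1-[3,4,5-tris(benzyloxy)phenyl]propyl}-2-[3,4,5-tris(benzyloxy)phenyl]chroman-3-yl 3,4,5-tris(benzyloxy)benzoate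
Conditions: 24 (excess), DCC, DMAP, CH2Cl2, rt → 40 °C
Reagents that add atoms: none
Why: Steglich esterification of both secondary alcohols in one operation; acylation occurs at oxygen, so C3 and C-β keep their configuration.

**Step 15**
Reactants: 25 heptadeca-O-benzyl ether of the target
Product: 26 target, (2R,3R)-5,7-dihydroxy-6-[(1R,2S)-2-(3,4,5-trihydroxybenzoyloxy)-3-(2,4,6-trihydroxyphenyl)-1-(3,4,5-trihydroxyphenyl)propyl]-2-(3,4,5-trihydroxyphenyl)chroman-3-yl 3,4,5-trihydroxybenzoate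
Conditions: H2 (1 atm), Pd(OH)2/C, THF/MeOH, rt
Reagents that add atoms: none
Why: Catalytic hydrogenolysis of the 17 benzyl ethers; the gallate esters and the ring-C C2–O1 bond should survive under these mild conditions, as is usual for benzyl-protected flavan-3-ol gallates, and no stereocentre is affected.

**Compound list**

1 | 3,4,5-tris(benzyloxy)benzaldehyde | O=Cc1cc(OCc2ccccc2)c(OCc2ccccc2)c(OCc2ccccc2)c1 | starting material
2 | ethyl (Z)-3-[3,4,5-tris(benzyloxy)phenyl]prop-2-enoate | CCOC(=O)/C=C\c1cc(OCc2ccccc2)c(OCc2ccccc2)c(OCc2ccccc2)c1 | intermediate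
3 | ethyl (2R,3R)-3-[3,4,5-tris(benzyloxy)phenyl]oxirane-2-carboxylate | CCOC(=O)[C@@H]1O[C@@H]1c1cc(OCc2ccccc2)c(OCc2ccccc2)c(OCc2ccccc2)c1 | intermediate
4 | [(2S,3R)-3-[3,4,5-tris(benzyloxy)phenyl]oxiran-2-yl]methanol | OC[C@@H]1O[C@@H]1c1cc(OCc2ccccc2)c(OCc2ccccc2)c(OCc2ccccc2)c1 | intermediate
5 | 3,5-bis(benzyloxy)phenol | Oc1cc(OCc2ccccc2)cc(OCc2ccccc2)c1 | starting material
6 | [3,5-bis(benzyloxy)phenoxy]tri(propan-2-yl)silane | CC(C)[Si](Oc1cc(OCc2ccccc2)cc(OCc2ccccc2)c1)(C(C)C)C(C)C | intermediate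
7 | {2,6-bis(benzyloxy)-4-[tri(propan-2-yl)silyloxy]phenyl}lithium | [Li]c1c(OCc2ccccc2)cc(O[Si](C(C)C)(C(C)C)C(C)C)cc1OCc1ccccc1 | intermediate (not isolated)
8 | {2,6-bis(benzyloxy)-4-[tri(propan-2-yl)silyloxy]phenyl}magnesium bromide | Br[Mg]c1c(OCc2ccccc2)cc(O[Si](C(C)C)(C(C)C)C(C)C)cc1OCc1ccccc1 | intermediate (not isolated)
9 | (2R,3R)-3-{2,6-bis(benzyloxy)-4-[tri(propan-2-yl)silyloxy]phenyl}-3-[3,4,5-tris(benzyloxy)phenyl]propane-1,2-diol | O[C@@H](CO)[C@H](c1cc(OCc2ccccc2)c(OCc2ccccc2)c(OCc2ccccc2)c1)c1c(OCc2ccccc2)cc(O[Si](C(C)C)(C(C)C)C(C)C)cc1OCc1ccccc1 | intermediate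
10 | sodium alkoxide of the 1-O-tosylate of 9 | [Na+].[O-][C@@H](COS(=O)(=O)c1ccc(C)cc1)[C@H](c1cc(OCc2ccccc2)c(OCc2ccccc2)c(OCc2ccccc2)c1)c1c(OCc2ccccc2)cc(O[Si](C(C)C)(C(C)C)C(C)C)cc1OCc1ccccc1 | intermediate (not isolated)
11 | (2R)-2-[(R)-{2,6-bis(benzyloxy)-4-[tri(propan-2-yl)silyloxy]phenyl}[3,4,5-tris(benzyloxy)phenyl]methyl]oxirane | C1O[C@@H]1[C@H](c1cc(OCc2ccccc2)c(OCc2ccccc2)c(OCc2ccccc2)c1)c1c(OCc2ccccc2)cc(O[Si](C(C)C)(C(C)C)C(C)C)cc1OCc1ccccc1 | intermediate
12 | 1,3,5-tris(benzyloxy)benzene | c1c(OCc2ccccc2)cc(OCc2ccccc2)cc1OCc1ccccc1 | starting material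
13 | [2,4,6-tris(benzyloxy)phenyl]lithium | [Li]c1c(OCc2ccccc2)cc(OCc2ccccc2)cc1OCc1ccccc1 | intermediate (not isolated)
14 | [2,4,6-tris(benzyloxy)phenyl]magnesium bromide | Br[Mg]c1c(OCc2ccccc2)cc(OCc2ccccc2)cc1OCc1ccccc1 | intermediate (not isolated)
15 | (2S,3R)-3-{2,6-bis(benzyloxy)-4-[tri(propan-2-yl)silyloxy]phenyl}-1-[2,4,6-tris(benzyloxy)phenyl]-3-[3,4,5-tris(benzyloxy)phenyl]propan-2-ol | O[C@@H](Cc1c(OCc2ccccc2)cc(OCc2ccccc2)cc1OCc1ccccc1)[C@H](c1cc(OCc2ccccc2)c(OCc2ccccc2)c(OCc2ccccc2)c1)c1c(OCc2ccccc2)cc(O[Si](C(C)C)(C(C)C)C(C)C)cc1OCc1ccccc1 | intermediate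
16 | (2S,3R)-3-[2,6-bis(benzyloxy)-4-hydroxyphenyl]-1-[2,4,6-tris(benzyloxy)phenyl]-3-[3,4,5-tris(benzyloxy)phenyl]propan-2-ol | O[C@@H](Cc1c(OCc2ccccc2)cc(OCc2ccccc2)cc1OCc1ccccc1)[C@H](c1cc(OCc2ccccc2)c(OCc2ccccc2)c(OCc2ccccc2)c1)c1c(OCc2ccccc2)cc(O)cc1OCc1ccccc1 | intermediate
17 | 4,6-bis(benzyloxy)-2-hydroxy-5-{(1R,2S)-2-hydroxy-3-[2,4,6-tris(benzyloxy)phenyl]-1-[3,4,5-tris(benzyloxy)phenyl]propyl}benzaldehyde | O[C@@H](Cc1c(OCc2ccccc2)cc(OCc2ccccc2)cc1OCc1ccccc1)[C@H](c1cc(OCc2ccccc2)c(OCc2ccccc2)c(OCc2ccccc2)c1)c1c(OCc2ccccc2)cc(O)c(C=O)c1OCc1ccccc1 | intermediate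
18 | (E)-3-[3,4,5-tris(benzyloxy)phenyl]prop-2-enal | O=C/C=C/c1cc(OCc2ccccc2)c(OCc2ccccc2)c(OCc2ccccc2)c1 | intermediate
19 | aldol adduct: 5,7-bis(benzyloxy)-4-hydroxy-2-[3,4,5-tris(benzyloxy)phenyl]chroman-3-carbaldehyde carrying the C6 side chain of 17 (C2 arranged as in 20, C3 and C4 not defined; catalyst-free form) | O[C@@H](Cc1c(OCc2ccccc2)cc(OCc2ccccc2)cc1OCc1ccccc1)[C@H](c1cc(OCc2ccccc2)c(OCc2ccccc2)c(OCc2ccccc2)c1)c1c(OCc2ccccc2)cc2c(c1OCc1ccccc1)C(O)C(C=O)[C@@H](c1cc(OCc3ccccc3)c(OCc3ccccc3)c(OCc3ccccc3)c1)O2 | intermediate (not isolated)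
20 | (2R)-5,7-bis(benzyloxy)-6-{(1R,2S)-2-hydroxy-3-[2,4,6-tris(benzyloxy)phenyl]-1-[3,4,5-tris(benzyloxy)phenyl]propyl}-2-[3,4,5-tris(benzyloxy)phenyl]-2H-chromene-3-carbaldehyde | O[C@@H](Cc1c(OCc2ccccc2)cc(OCc2ccccc2)cc1OCc1ccccc1)[C@H](c1cc(OCc2ccccc2)c(OCc2ccccc2)c(OCc2ccccc2)c1)c1c(OCc2ccccc2)cc2c(c1OCc1ccccc1)C=C(C=O)[C@@H](c1cc(OCc3ccccc3)c(OCc3ccccc3)c(OCc3ccccc3)c1)O2 | intermediate
21 | (2R)-2H-chromen-3-yl formate corresponding to 20 (enol formate) | O[C@@H](Cc1c(OCc2ccccc2)cc(OCc2ccccc2)cc1OCc1ccccc1)[C@H](c1cc(OCc2ccccc2)c(OCc2ccccc2)c(OCc2ccccc2)c1)c1c(OCc2ccccc2)cc2c(c1OCc1ccccc1)C=C(OC=O)[C@@H](c1cc(OCc3ccccc3)c(OCc3ccccc3)c(OCc3ccccc3)c1)O2 | intermediate (not isolated)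
22 | (2R)-5,7-bis(benzyloxy)-6-{(1R,2S)-2-hydroxy-3-[2,4,6-tris(benzyloxy)phenyl]-1-[3,4,5-tris(benzyloxy)phenyl]propyl}-2-[3,4,5-tris(benzyloxy)phenyl]chroman-3-one | O[C@@H](Cc1c(OCc2ccccc2)cc(OCc2ccccc2)cc1OCc1ccccc1)[C@H](c1cc(OCc2ccccc2)c(OCc2ccccc2)c(OCc2ccccc2)c1)c1c(OCc2ccccc2)cc2c(c1OCc1ccccc1)CC(=O)[C@@H](c1cc(OCc3ccccc3)c(OCc3ccccc3)c(OCc3ccccc3)c1)O2 | intermediate
23 | (2R,3R)-5,7-bis(benzyloxy)-6-{(1R,2S)-2-hydroxy-3-[2,4,6-tris(benzyloxy)phenyl]-1-[3,4,5-tris(benzyloxy)phenyl]propyl}-2-[3,4,5-tris(benzyloxy)phenyl]chroman-3-ol | O[C@@H](Cc1c(OCc2ccccc2)cc(OCc2ccccc2)cc1OCc1ccccc1)[C@H](c1cc(OCc2ccccc2)c(OCc2ccccc2)c(OCc2ccccc2)c1)c1c(OCc2ccccc2)cc2c(c1OCc1ccccc1)C[C@@H](O)[C@@H](c1cc(OCc3ccccc3)c(OCc3ccccc3)c(OCc3ccccc3)c1)O2 | intermediate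
24 | 3,4,5-tris(benzyloxy)benzoic acid | OC(=O)c1cc(OCc2ccccc2)c(OCc2ccccc2)c(OCc2ccccc2)c1 | starting material
25 | heptadeca-O-benzyl ether of the target (name as in step 14) | O=C(O[C@@H](Cc1c(OCc2ccccc2)cc(OCc2ccccc2)cc1OCc1ccccc1)[C@H](c1cc(OCc2ccccc2)c(OCc2ccccc2)c(OCc2ccccc2)c1)c1c(OCc2ccccc2)cc2c(c1OCc1ccccc1)C[C@@H](OC(=O)c1cc(OCc3ccccc3)c(OCc3ccccc3)c(OCc3ccccc3)c1)[C@@H](c1cc(OCc3ccccc3)c(OCc3ccccc3)c(OCc3ccccc3)c1)O2)c1cc(OCc2ccccc2)c(OCc2ccccc2)c(OCc2ccccc2)c1 | intermediate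
26 | (2R,3R)-5,7-dihydroxy-6-[(1R,2S)-2-(3,4,5-trihydroxybenzoyloxy)-3-(2,4,6-trihydroxyphenyl)-1-(3,4,5-trihydroxyphenyl)propyl]-2-(3,4,5-trihydroxyphenyl)chroman-3-yl 3,4,5-trihydroxybenzoate | O=C(O[C@@H](Cc1c(O)cc(O)cc1O)[C@H](c1cc(O)c(O)c(O)c1)c1c(O)cc2c(c1O)C[C@@H](OC(=O)c1cc(O)c(O)c(O)c1)[C@@H](c1cc(O)c(O)c(O)c1)O2)c1cc(O)c(O)c(O)c1 | target

**Step count**

Total step count: 15. Longest linear sequence: 13 steps (1, 2, 3, 5, 6, 7, 8, 9, 11, 12, 13, 14, 15); steps 4 and 10 are side branches.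

**Steps most likely to fail, with fallbacks**

Step 11. The aldol closure onto the strongly electron-rich, doubly ortho-substituted formyl carbon may be slow. Reversible oxa-Michael addition could then erode facial control at C2, or C-alkylation at C8 could take over. The fallback replaces the formyl helper on C3 by a nitro group and the enamine by a more nucleophilic nitronate. It sets out from 1 and 17 and comes back at 22. Henry condensation of 1 with nitromethane (NH4OAc, AcOH, 90 °C) gives (E)-1,2,3-tris(benzyloxy)-5-(2-nitroethenyl)benzene F1. The known asymmetric oxa-Michael–Henry–dehydration of salicylaldehydes with nitroalkenes, run on 17 and F1 with a chiral bifunctional pyrrolidine–thiourea amine, closes ring C again at C3–C4 and gives the (2R)-3-nitro-2H-chromene F2; its C2 epimer is a diastereomer and is removed by chromatography. Reduction of the nitroalkene with Fe powder in aqueous AcOH and hydrolysis of the resulting enamine then gives ketone 22.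

Step 5. SN2 attack by the doubly ortho-substituted aryl-copper species at a secondary benzylic carbon may be sterically retarded. Attack at C2 of the epoxy alcohol, epoxide isomerisation, or benzylic deprotonation of the benzyl ethers during lithiation could then compete. The fallback drops the aryl-metal altogether and uses the arene as a π-nucleophile. It sets out from 4 and 6 and comes back at 9. Friedel–Crafts arylation of 4 with 6 (BF3·OEt2, CH2Cl2, −78 °C, or (CF3)2CHOH without Lewis acid) should open the benzylic epoxide carbon with inversion. The bulky silyloxy group should steer substitution to the position between the two benzyloxy groups, and any regioisomer is removed by chromatography. This detour makes no new compound (F0).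

Step 12. The peroxide may attack the electron-rich rings or epoxidise C3=C4 instead of inducing alkenyl migration, and the basic methanolysis may epimerise C2 of the ketone. The fallback exchanges the C3 carbon for nitrogen instead of oxygen. It sets out from 20 and comes back at 22. Pinnick oxidation (NaClO2, NaH2PO4, 2-methyl-2-butene, t-BuOH/H2O) gives the 2H-chromene-3-carboxylic acid F3. Curtius rearrangement ((PhO)2P(O)N3, Et3N, toluene, 80 °C, then t-BuOH) gives the tert-butyl enecarbamate F4. Hydrolysis with aqueous oxalic acid in THF then releases ketone 22 under non-basic conditions.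

**Further compounds**

F1 | step 11 | (E)-1,2,3-tris(benzyloxy)-5-(2-nitroethenyl)benzene | [O-][N+](=O)/C=C/c1cc(OCc2ccccc2)c(OCc2ccccc2)c(OCc2ccccc2)c1
F2 | step 11 | (2R)-5,7-bis(benzyloxy)-6-{(1R,2S)-2-hydroxy-3-[2,4,6-tris(benzyloxy)phenyl]-1-[3,4,5-tris(benzyloxy)phenyl]propyl}-3-nitro-2-[3,4,5-tris(benzyloxy)phenyl]-2H-chromene | O[C@@H](Cc1c(OCc2ccccc2)cc(OCc2ccccc2)cc1OCc1ccccc1)[C@H](c1cc(OCc2ccccc2)c(OCc2ccccc2)c(OCc2ccccc2)c1)c1c(OCc2ccccc2)cc2c(c1OCc1ccccc1)C=C([N+](=O)[O-])[C@@H](c1cc(OCc3ccccc3)c(OCc3ccccc3)c(OCc3ccccc3)c1)O2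
F0 | step 5 | none | none
F3 | step 12 | (2R)-5,7-bis(benzyloxy)-6-{(1R,2S)-2-hydroxy-3-[2,4,6-tris(benzyloxy)phenyl]-1-[3,4,5-tris(benzyloxy)phenyl]propyl}-2-[3,4,5-tris(benzyloxy)phenyl]-2H-chromene-3-carboxylic acid | O[C@@H](Cc1c(OCc2ccccc2)cc(OCc2ccccc2)cc1OCc1ccccc1)[C@H](c1cc(OCc2ccccc2)c(OCc2ccccc2)c(OCc2ccccc2)c1)c1c(OCc2ccccc2)cc2c(c1OCc1ccccc1)C=C(C(=O)O)[C@@H](c1cc(OCc3ccccc3)c(OCc3ccccc3)c(OCc3ccccc3)c1)O2
F4 | step 12 | tert-butyl N-[(2R)-5,7-bis(benzyloxy)-6-{(1R,2S)-2-hydroxy-3-[2,4,6-tris(benzyloxy)phenyl]-1-[3,4,5-tris(benzyloxy)phenyl]propyl}-2-[3,4,5-tris(benzyloxy)phenyl]-2H-chromen-3-yl]carbamate | O[C@@H](Cc1c(OCc2ccccc2)cc(OCc2ccccc2)cc1OCc1ccccc1)[C@H](c1cc(OCc2ccccc2)c(OCc2ccccc2)c(OCc2ccccc2)c1)c1c(OCc2ccccc2)cc2c(c1OCc1ccccc1)C=C(NC(=O)OC(C)(C)C)[C@@H](c1cc(OCc3ccccc3)c(OCc3ccccc3)c(OCc3ccccc3)c1)O2
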